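## Structural features

The target 23 is a 2,3-dimethylchroman-4-one whose carbocycle is a dearomatised acylphloroglucinol. C7 is a ketone, C5 an enol hydrogen-bonded to the C4 carbonyl, C4a=C8a a vinylogous ester, and C8 an all-carbon quaternary stereocentre that carries a prenyl group and a CH2 link to a cyclobutane. C6 bears the (S)-configured chain CH(n-Pr)CH2CO2H. In the cyclobutane the link sits on C1', a gem-dimethyl group on C2' and an isopropenyl group on C3', with C1' and C3' cis. The six stereocentres form four groups that can hardly control one another: the adjacent cis pair C2/C3 (2R,3S), the isolated C8 (R), the side-chain carbon (S) and the 1,3-related cyclobutane pair (1'S,3'R). Fragile points are C3–H next to the C4 ketone (cis-to-trans epimerisation and retro-oxa-Michael opening under base), the triketone enol, and the isopropenylcyclobutane and prenyl alkenes, which under strong acid give cyclobutylcarbinyl cations that ring-expand. The real difficulty lies in C8, which is remote from every other stereocentre, and in the strained cis-cyclobutane with a quaternary ring carbon. The key step exploits the fact that C1' carries exactly one exocyclic carbon and is bonded to the quaternary C2'. At the carboxyl oxidation level, C1'–C2' is the bond formed when the quaternary α-carbon of a 2,2-dimethylcyclopentanone shifts to a diazo-bearing α'-carbon and the carbonyl carbon leaves the ring.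

## Logic of the disconnections

23 to 22: the acid and the C5 enol oxygen are joined through the acyl–O5 bond. In 22 the two groups mask each other, so C7–O is the only acidic site left and no protecting group is needed. The forward hydrolysis must open only this enol ester and must not touch C3.

22 to 20 and 21: the C8–CH2(prenyl) bond is cut. Removing the prenyl group rearomatises the ring, and a reactive allylic electrophile is the right group to add last to a hindered carbon. The quaternary stereocentre and the dienone are traded for a flat phenol. The forward step needs C- over O-alkylation, C8 over C6, and catalyst control of the phenolate face.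

20 to 18 and 12: the C8–CH2(link) bond is cut. C8 is the only free ring position and is ortho to the only free hydroxyl, and the cut divides the molecule into two halves whose stereocentres do not interact. The forward step must join and reduce without strong acid (cyclobutylcarbinyl cation) and without epimerising the α-carbon of 12.

12 to 11: a change of oxidation level only, so that the product of the key step is used directly.

11 to 8 (key): the cyclobutane bond C1–C2 is cut and C2 is reattached to the carboxyl carbon, which returns that carbon to the ring as a ketone. A strained ring with two stereocentres becomes a cyclopentanone with one. The forward step needs the diazo group on the only enolisable carbon and face-selective protonation at C1. The descriptor at the link-bearing carbon changes from R in 11 and 12 to S in 20 to 23 only through the priority rules.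

8 to 6: the diazo group is removed; C2 is quaternary, so only C5 can carry it.

6 to 1, 2 and 3: the C3–isopropenyl bond and one C2–CH3 bond are cut. Conjugate addition creates the enolate exactly where the second methyl group is needed. Three commercial compounds result. The forward step needs enantioface control at C3 and C-alkylation of a hindered enolate.

18 to 17: the O1–C2 bond of the pyranone is cut (oxa-Michael). The lactone already occupies the other ortho oxygen, so only one hydroxyl can close. Two stereocentres are removed. The forward step needs catalyst-controlled O–C bond formation and cis-selective protonation.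

17 to 15 and 16: the aryl–acyl bond C4–C4a is cut. The forward acylation must go para to the hindered hydroxyl and not between the two hydroxyls.

15 to 13 and 14: the aryl–CH bond and the acyl–O bond of the lactone are cut. The threefold symmetry of 13 makes all positions equivalent. The forward step needs enantioface control and a single annulation.

## Other disconnections considered

Alternative 1: The cut runs through C2–C3 and O1–C8a of the pyranone. The enol lactone A1 (the same structure as 22) would come from the bis-silyl dienol ether A2 and acetaldehyde A3. In the forward step a chiral titanium binaphtholate Lewis acid brings the carbonyl carbon of A3 onto the diene terminus C3; the aldehyde oxygen then adds to C8a and silanol is lost.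
- In favour: the base-sensitive cis-2,3-dimethylpyranone would be made last and would never have to survive alkylation or prenylation. On this point the alternative is better than the chosen plan, which carries the cis pair through three steps.
- Against: A2 needs a double silylation of a polycarbonyl compound with defined regiochemistry and enol ether geometry. C3 then depends on that geometry and on endo/exo topology. A3 is small, volatile and enolisable, which makes face discrimination hard. The Lewis acid meets an acid-sensitive isopropenylcyclobutane and a C8 centre that may oppose the catalyst.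
- Structure: only the heterocycle is addressed; the cyclobutane and C8 would still need the chemistry of steps 1 to 4, 8 and 9.
- Mechanism: a cycloaddition–elimination whose stereochemical course is less predictable here than an alkaloid-catalysed oxa-Michael closure.
- Step economy: silylation plus cycloaddition replaces acylation plus closure, so the two are equal.

Alternative 2: The cut is the C6–C7 bond of the carbocycle. The trione ester A4 would come from the 3,3-dialkylpyran-2,4-dione A5. An alkoxide opens the lactone, and the terminal carbanion of the resulting 3,5-dioxo ester closes onto the new ester in a Claisen-type condensation.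
- In favour: C8 is built by ordinary enolate alkylations of a malonate, with no dearomatisation and no C/O ambiguity, and the ring-forming event is driven by the stabilised trione enolate. The positions of the ring substituents are fixed by construction, so on ring regiochemistry the alternative is the equal or the better of the chosen plan (no question of the kind raised in step 6).
- Against: the configuration at C8 requires telling apart the two carboxyl groups of a malonate that carries two primary alkyl groups of similar size. The terminal deprotonation needs a dianion and competes with retro-Claisen cleavage. C4a must still be acylated and the pyranone closed onto one of two enol oxygens.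
- Structure: the ring is made de novo, but the cyclobutane still needs a separate route.
- Mechanism: ionic acyl transfers, robust in themselves.
- Step economy: clearly longer.

Alternative 3: The cut is the bond from C6 to the side chain together with the lactone C–O bond. The enol lactone A6 would come from the prochiral trione A7 and 14 under a chiral triazolium-derived carbene. The unsaturated acyl azolium is attacked by one flanking methylene carbon and then acylates the neighbouring enol oxygen.
- In favour: C8 and the side-chain centre would be set in one catalytic step from a symmetric precursor, and no separate face-selective prenylation is needed. For the carbocyclic half the alternative is better in step economy.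
- Against: the catalyst must choose between two methylene carbons that differ only through remote prenyl and cyclobutylmethyl groups, and also between the enal faces, so four stereoisomers are possible. A7 has several O- and C-nucleophilic sites. Making A7 needs alkylation of a trione with a β-branched cyclobutylmethyl electrophile. Acylation at C4a and pyranone closure still follow.
- Structure: the cyclobutane must exist beforehand.
- Mechanism: the same acyl azolium chemistry as step 5, but with group selection on top of face selection (in step 5 the nucleophile is threefold symmetric).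
- Step economy: shorter than the chosen plan if the selection works, more wasteful if it does not.

Key step: step 3

Assumption: in the catalyst-controlled steps 1, 5, 7 and 9 the enantiomer of the ligand, carbene precursor or alkaloid is the one that leads to the configuration drawn; the sense is assigned by analogy with the closest known substrates, and the mirror-image or pseudo-enantiomeric catalyst is taken if a first run shows the opposite sense.

## Steps

Step 1
Reactants: 1 2-methylcyclopent-2-en-1-one; 2 2-bromopropene; 3 iodomethane
Product: 6 (3R)-2,2-dimethyl-3-(prop-1-en-2-yl)cyclopentan-1-one, via isopropenylmagnesium bromide 4 (not isolated), via bromomagnesium enolate 5 (not isolated)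
Conditions: 2, Mg, 2-MeTHF, 40 °C; then 1, Cu(OTf)2 (3 mol %), chiral hydroxyalkyl imidazolinium salt as NHC precursor (4 mol %), Et2O, −30 °C; then 3, DMPU, −30 °C → rt
Reagents that add atoms: none
Why: Copper-catalysed asymmetric conjugate addition of a Grignard reagent to an α-substituted cyclic enone with alkylative trapping of the magnesium enolate: the chiral NHC–copper complex selects the face of C3 to which the isopropenyl group is delivered (3R), and the enolate exists only across C1–C2, so iodomethane can add only at C2 and turns it into the gem-dimethyl carbon (no stereocentre).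

Step 2
Reactants: 6 (3R)-2,2-dimethyl-3-(prop-1-en-2-yl)cyclopentan-1-one
Product: 8 (3R)-5-diazo-2,2-dimethyl-3-(prop-1-en-2-yl)cyclopentan-1-one, via trifluoroacetyl ketone 7 (not isolated)
Conditions: LiN(SiMe3)2, THF, −78 °C; CF3CO2CH2CF3, −78 °C; aq HCl; then MsN3, Et3N, H2O, MeCN, rt
Reagents that add atoms: methanesulfonyl azide, CS(=O)(=O)N=[N+]=[N-]; 2,2,2-trifluoroethyl trifluoroacetate, O=C(OCC(F)(F)F)C(F)(F)F (its acyl group stays only in 7)
Why: Detrifluoroacetylative diazo transfer: C2 is quaternary, so the enolate and the Claisen-type trifluoroacetylation can occur only at C5, and the activated 1,3-dicarbonyl compound 7 takes the diazo group from mesyl azide while the trifluoroacetyl group leaves as the N-acyl sulfonamide. C3 is not enolisable and keeps its configuration.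

Step 3
Reactants: 8 (3R)-5-diazo-2,2-dimethyl-3-(prop-1-en-2-yl)cyclopentan-1-one
Product: 11 methyl (1R,3R)-2,2-dimethyl-3-(prop-1-en-2-yl)cyclobutane-1-carboxylate, via cyclobutylidene ketene 9 (not isolated), via ester enol 10 (not isolated)
Conditions: hν (365 nm LED, or medium-pressure Hg lamp through Pyrex), degassed MeOH, 0 °C → rt
Reagents that add atoms: methanol, CO
Why: Excitation of the cyclic diazo ketone, which is locked s-cis, expels N2 while the quaternary carbon C2 shifts from the carbonyl carbon to C5 (Wolff rearrangement); this forms the C5–C2 bond and gives ketene 9, to which methanol adds to give ester enol 10 and, after tautomerisation, ester 11. The closest known reaction type is the photochemical Wolff ring contraction of 2-diazocyclopentanones to cyclobutanecarboxylates. The four-membered ring is closed by a 1,2-carbon shift inside the five-membered ring (ring contraction with extrusion of the carbonyl carbon as the exocyclic carboxyl carbon), not by an exo or endo cyclisation of a chain. The new stereocentre C1 arises when the planar enol 10 is protonated: the isopropenyl group on C3 lies across the small ring and shields its own face, so the proton should enter anti to it and leave the ester cis; the controlling element is the C3 stereocentre, which is itself untouched. The step needs migration instead of O–H insertion of a free carbene, which the enforced s-cis geometry favours; a single migrating bond, secured because C2 is the only carbon on the carbonyl group besides C5; and no reaction at the isolated alkene, which does not absorb at this wavelength and cannot reach the carbene carbon. If protonation is not fully selective, deprotonation with LiN(i-Pr)2 and kinetic reprotonation by a hindered phenol from the open face corrects the mixture.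

Step 4
Reactants: 11 methyl (1R,3R)-2,2-dimethyl-3-(prop-1-en-2-yl)cyclobutane-1-carboxylate
Product: 12 (1R,3R)-2,2-dimethyl-3-(prop-1-en-2-yl)cyclobutane-1-carbaldehyde
Conditions: i-Bu2AlH (1.1 equiv), CH2Cl2, −78 °C; MeOH, then aq Rochelle salt
Reagents that add atoms: none
Why: Partial reduction of an ester by a dialkylaluminium hydride: the tetrahedral aluminium hemiacetal of this α-branched ester is stable at −78 °C and releases the aldehyde only on work-up, so no second hydride is added; no base is present, so C1 is not epimerised.

Step 5
Reactants: 13 phloroglucinol (benzene-1,3,5-triol); 14 (E)-hex-2-enal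
Product: 15 (4S)-5,7-dihydroxy-4-propylchroman-2-one
Conditions: 13 (3 equiv), chiral aminoindanol-derived N-mesityl triazolium chloride (10 mol %), i-Pr2NEt (20 mol %), 3,3',5,5'-tetra-tert-butyl-4,4'-diphenoquinone (1.1 equiv), THF, rt
Reagents that add atoms: none
Why: Carbene-catalysed oxidative annulation: the enal is converted through its Breslow intermediate and oxidation into a catalyst-bound α,β-unsaturated acyl azolium, a ring carbon of the triphenol adds to its β-carbon (directly or by O-acylation and [3,3] shift), and the neighbouring hydroxyl closes the lactone and frees the carbene. The chiral triazolium shields one face of the acyl azolium and so sets C4 (4S); the threefold symmetry of 13 removes any question of regiochemistry and its excess suppresses a second annulation.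

Step 6
Reactants: 15 (4S)-5,7-dihydroxy-4-propylchroman-2-one; 16 tigloyl chloride [(E)-2-methylbut-2-enoyl chloride]
Product: 17 (4S)-5,7-dihydroxy-8-[(E)-2-methylbut-2-enoyl]-4-propylchroman-2-one
Conditions: AlCl3 (3.5 equiv), PhNO2/CH2Cl2, 0 °C → rt; cold dilute HCl
Reagents that add atoms: none
Why: Friedel–Crafts acylation: C8 (coumarin numbering) is ortho to the 7-hydroxyl and para to the 5-hydroxyl, the pattern that directs electrophiles in 4-substituted resorcinols and in orcinol, whereas C6 is only ortho to both; the lactone oxygen is a weak donor and does not change this. Low temperature and a cold quench keep the tigloyl phenol from closing to the pyranone without stereocontrol; C4 is not affected.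

Step 7
Reactants: 17 (4S)-5,7-dihydroxy-8-[(E)-2-methylbut-2-enoyl]-4-propylchroman-2-one
Product: 18 (4S,8R,9S)-5-hydroxy-8,9-dimethyl-4-propyl-3,4,8,9-tetrahydro-2H,10H-pyrano[2,3-f]chromene-2,10-dione (cis-2,3-dimethylchroman-4-one fused to the dihydrocoumarin)
Conditions: (−)-quinine (20 mol %), PhCl, rt
Reagents that add atoms: none
Why: Cinchona-alkaloid-catalysed intramolecular oxa-Michael addition: the 7-hydroxyl is the only hydroxyl ortho to the enone (the other ortho oxygen is the lactone oxygen), the quinine-bound phenol adds to one face of the β-carbon and sets C8 (8R), and kinetic protonation of the enol on the face away from the new methyl group gives the cis isomer (9S). This closure is known for 7-hydroxy-8-tigloylcoumarins; the weakly basic medium leaves the cis pair and C4 unchanged.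

Step 8
Reactants: 18 (4S,8R,9S)-5-hydroxy-8,9-dimethyl-4-propyl-3,4,8,9-tetrahydro-2H,10H-pyrano[2,3-f]chromene-2,10-dione; 12 (1R,3R)-2,2-dimethyl-3-(prop-1-en-2-yl)cyclobutane-1-carbaldehyde
Product: 20 (4S,8R,9S)-6-{[(1S,3R)-2,2-dimethyl-3-(prop-1-en-2-yl)cyclobutyl]methyl}-5-hydroxy-8,9-dimethyl-4-propyl-3,4,8,9-tetrahydro-2H,10H-pyrano[2,3-f]chromene-2,10-dione, via ortho-quinone methide 19 (not isolated)
Conditions: Hantzsch ester (diethyl 2,6-dimethyl-1,4-dihydropyridine-3,5-dicarboxylate, 1.5 equiv), L-proline (20 mol %), CH2Cl2, rt
Reagents that add atoms: none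
Why: Three-component reductive alkylation (Knoevenagel-type condensation followed by transfer hydrogenation): the aldehyde condenses at the only unsubstituted ring carbon, which is ortho to the free hydroxyl, to give ortho-quinone methide 19, and the Hantzsch ester reduces 19 at once to the benzylic CH2 group with rearomatisation. No stereocentre is formed; the medium is neither strongly acidic nor strongly basic, so no cyclobutylcarbinyl cation arises, and epimerisation at C1 of 12 would need a tetrasubstituted exocyclic enamine next to the quaternary carbon, which is disfavoured.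

Step 9
Reactants: 20 (4S,8R,9S)-6-{[(1S,3R)-2,2-dimethyl-3-(prop-1-en-2-yl)cyclobutyl]methyl}-5-hydroxy-8,9-dimethyl-4-propyl-3,4,8,9-tetrahydro-2H,10H-pyrano[2,3-f]chromene-2,10-dione; 21 tert-butyl (3-methylbut-2-en-1-yl) carbonate
Product: 22 (4S,6R,8R,9S)-6-{[(1S,3R)-2,2-dimethyl-3-(prop-1-en-2-yl)cyclobutyl]methyl}-8,9-dimethyl-6-(3-methylbut-2-en-1-yl)-4-propyl-3,4,8,9-tetrahydro-2H-pyrano[2,3-f]chromene-2,5,10(6H)-trione (enol lactone of the target)
Conditions: Pd2(dba)3 (2.5 mol %), (R,R)-DACH-phenyl Trost ligand (7.5 mol %), toluene, 0 °C → rt
Reagents that add atoms: none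
Why: Tsuji–Trost allylic alkylation with dearomatisation: zerovalent palladium ionises 21 to a π-prenyl complex with loss of CO2, the tert-butoxide formed deprotonates the phenol, and the phenolate attacks the unsubstituted allyl terminus through its ortho carbon C6 (C8 of the target), the less hindered of the two ortho carbons; O-prenylation is reversible under the catalyst, C-prenylation to the vinylogous triketone is not. The new quaternary centre (6R) is set by the chiral ligand, which differentiates the two faces of the planar phenolate; the existing stereocentres are too remote to do so.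

Step 10
Reactants: 22 (4S,6R,8R,9S)-6-{[(1S,3R)-2,2-dimethyl-3-(prop-1-en-2-yl)cyclobutyl]methyl}-8,9-dimethyl-6-(3-methylbut-2-en-1-yl)-4-propyl-3,4,8,9-tetrahydro-2H-pyrano[2,3-f]chromene-2,5,10(6H)-trione
Product: 23 (3S)-3-[(2R,3S,8R)-8-{[(1S,3R)-2,2-dimethyl-3-(prop-1-en-2-yl)cyclobutyl]methyl}-5-hydroxy-2,3-dimethyl-8-(3-methylbut-2-en-1-yl)-4,7-dioxo-3,4,7,8-tetrahydro-2H-chromen-6-yl]hexanoic acid
Conditions: LiOH (3 equiv), THF/H2O 3:1, 0 °C; then cold dilute HCl to pH 3–4
Reagents that add atoms: lithium hydroxide, [Li+].[OH-]
Why: Saponification of an enol ester that is a vinylogous anhydride: hydroxide attacks the lactone carbonyl far faster than it removes the C3 proton of the pyranone, and the ring-opened carboxylate–enolate dianion resists further deprotonation, so the cis-2,3-dimethyl pair, C8 and the side-chain centre are kept; acidification gives the enol acid 23.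

## Compound list

1 | 2-methylcyclopent-2-en-1-one | CC1=CCCC1=O | starting material
2 | 2-bromopropene | C=C(C)Br | starting material
3 | iodomethane | CI | starting material
4 | isopropenylmagnesium bromide | C=C(C)[Mg]Br | intermediate
5 | bromomagnesium (3R)-2-methyl-3-(prop-1-en-2-yl)cyclopent-1-en-1-olate | C=C(C)[C@H]1CCC(O[Mg]Br)=C1C | intermediate
6 | (3R)-2,2-dimethyl-3-(prop-1-en-2-yl)cyclopentan-1-one | C=C(C)[C@H]1CCC(=O)C1(C)C | intermediate
7 | (3R)-2,2-dimethyl-3-(prop-1-en-2-yl)-5-(2,2,2-trifluoro-1-hydroxyethylidene)cyclopentan-1-one (enol form of the 5-trifluoroacetyl ketone) | C=C(C)[C@H]1CC(=C(O)C(F)(F)F)C(=O)C1(C)C | intermediate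
8 | (3R)-5-diazo-2,2-dimethyl-3-(prop-1-en-2-yl)cyclopentan-1-one | C=C(C)[C@H]1CC(=[N+]=[N-])C(=O)C1(C)C | intermediate
9 | [(3R)-2,2-dimethyl-3-(prop-1-en-2-yl)cyclobutylidene]methanone (ketene) | C=C(C)[C@H]1CC(=C=O)C1(C)C | intermediate
10 | [(3R)-2,2-dimethyl-3-(prop-1-en-2-yl)cyclobutylidene](methoxy)methanol (ester enol) | C=C(C)[C@H]1CC(=C(O)OC)C1(C)C | intermediate
11 | methyl (1R,3R)-2,2-dimethyl-3-(prop-1-en-2-yl)cyclobutane-1-carboxylate (cis) | C=C(C)[C@H]1C[C@@H](C(=O)OC)C1(C)C | intermediate
12 | (1R,3R)-2,2-dimethyl-3-(prop-1-en-2-yl)cyclobutane-1-carbaldehyde (cis) | C=C(C)[C@H]1C[C@@H](C=O)C1(C)C | intermediate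
13 | phloroglucinol (benzene-1,3,5-triol) | Oc1cc(O)cc(O)c1 | starting material
14 | (E)-hex-2-enal | CCC/C=C/C=O | starting material
15 | (4S)-5,7-dihydroxy-4-propylchroman-2-one | O=C1C[C@H](CCC)c2c(O)cc(O)cc2O1 | intermediate
16 | tigloyl chloride [(E)-2-methylbut-2-enoyl chloride] | C/C=C(\C)C(Cl)=O | starting material
17 | (4S)-5,7-dihydroxy-8-[(E)-2-methylbut-2-enoyl]-4-propylchroman-2-one | C/C=C(\C)C(=O)c1c(O)cc(O)c2c1OC(=O)C[C@@H]2CCC | intermediate
18 | (4S,8R,9S)-5-hydroxy-8,9-dimethyl-4-propyl-3,4,8,9-tetrahydro-2H,10H-pyrano[2,3-f]chromene-2,10-dione | O=C1C[C@H](CCC)c2c(O)cc3O[C@H](C)[C@H](C)C(=O)c3c2O1 | intermediate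
19 | ortho-quinone methide from 18 and 12: (4S,8R,9S)-6-{[(1S,3R)-2,2-dimethyl-3-(prop-1-en-2-yl)cyclobutyl]methylidene}-8,9-dimethyl-4-propyl-3,4,8,9-tetrahydro-2H-pyrano[2,3-f]chromene-2,5,10(6H)-trione | C=C(C)[C@H]1C[C@@H](C=C2C(=O)C3=C(OC(=O)C[C@@H]3CCC)C4=C2O[C@H](C)[C@H](C)C4=O)C1(C)C | intermediate
20 | (4S,8R,9S)-6-{[(1S,3R)-2,2-dimethyl-3-(prop-1-en-2-yl)cyclobutyl]methyl}-5-hydroxy-8,9-dimethyl-4-propyl-3,4,8,9-tetrahydro-2H,10H-pyrano[2,3-f]chromene-2,10-dione | C=C(C)[C@H]1C[C@@H](Cc2c(O)c3[C@@H](CCC)CC(=O)Oc3c4c2O[C@H](C)[C@H](C)C4=O)C1(C)C | intermediate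
21 | tert-butyl (3-methylbut-2-en-1-yl) carbonate | CC(C)=CCOC(=O)OC(C)(C)C | starting material
22 | (4S,6R,8R,9S)-6-{[(1S,3R)-2,2-dimethyl-3-(prop-1-en-2-yl)cyclobutyl]methyl}-8,9-dimethyl-6-(3-methylbut-2-en-1-yl)-4-propyl-3,4,8,9-tetrahydro-2H-pyrano[2,3-f]chromene-2,5,10(6H)-trione | C=C(C)[C@H]1C[C@@H](C[C@@]2(CC=C(C)C)C(=O)C3=C(OC(=O)C[C@@H]3CCC)C4=C2O[C@H](C)[C@H](C)C4=O)C1(C)C | intermediate
23 | (3S)-3-[(2R,3S,8R)-8-{[(1S,3R)-2,2-dimethyl-3-(prop-1-en-2-yl)cyclobutyl]methyl}-5-hydroxy-2,3-dimethyl-8-(3-methylbut-2-en-1-yl)-4,7-dioxo-3,4,7,8-tetrahydro-2H-chromen-6-yl]hexanoic acid | C=C(C)[C@H]1C[C@@H](C[C@@]2(CC=C(C)C)C(=O)C([C@@H](CCC)CC(=O)O)=C(O)C3=C2O[C@H](C)[C@H](C)C3=O)C1(C)C | target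

## Step count and least certain steps

Total: 10 steps. Longest linear sequence: 7 steps (steps 1 to 4, then 8 to 10); the aromatic branch (steps 5 to 7) joins at step 8.

Step 3 (key). Material may be lost through O–H insertion of the carbene into methanol and through inefficient contraction to the strained ring, and the ester enol may be protonated from both faces. The fallback sets out from 6 and comes back at 11. The lithium enolate of 6 (LiN(SiMe3)2, THF, −78 °C) is chlorinated with CF3SO2Cl to (3R)-5-chloro-2,2-dimethyl-3-(prop-1-en-2-yl)cyclopentan-1-one F1 (C5 epimers). NaOMe in MeOH then brings about the semibenzilic (quasi-Favorskii) contraction: methoxide adds to the carbonyl group and the same quaternary carbon shifts to C5 with loss of chloride, so 11 is reached without a carbene. An epimer mixture at C1 is corrected by the kinetic reprotonation named in step 3.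

Step 1. Enantioface selection may be low with an alkenyl Grignard reagent on this α-substituted five-ring enone, and C-methylation of the hindered magnesium enolate may be sluggish. The fallback sets out from 2 (through 4) and comes back at 8. Grignard reagent 4 is borylated with 2-isopropoxy-4,4,5,5-tetramethyl-1,3,2-dioxaborolane to 4,4,5,5-tetramethyl-2-(prop-1-en-2-yl)-1,3,2-dioxaborolane F2. Hayashi–Miyaura addition to commercial cyclopent-2-en-1-one ([Rh(cod)Cl]2, (S)-BINAP, aq KOH, dioxane), a substrate class with dependable enantiocontrol, gives (3S)-3-(prop-1-en-2-yl)cyclopentan-1-one F3. The less hindered α-carbon is blocked with Me2NCH(OMe)2 as (4S,E)-2-[(dimethylamino)methylidene]-4-(prop-1-en-2-yl)cyclopentan-1-one F4. Two α'-methylations (LiN(i-Pr)2, MeI) lead through (3S,E)-5-[(dimethylamino)methylidene]-2-methyl-3-(prop-1-en-2-yl)cyclopentan-1-one F5 to (3R,E)-5-[(dimethylamino)methylidene]-2,2-dimethyl-3-(prop-1-en-2-yl)cyclopentan-1-one F6. Deformylative diazo transfer with TsN3 then gives 8 directly.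

Step 5. Face control may be insufficient with a small alkyl enal and a very reactive symmetric triphenol, and a second annulation may occur. The fallback sets out from 14 and comes back at 15.
- Pinnick oxidation (NaClO2, NaH2PO4, 2-methylbut-2-ene) gives (E)-hex-2-enoic acid F7.
- Pivaloyl chloride and Et3N give (E)-hex-2-enoic pivalic anhydride F8.
- (R)-4-Phenyloxazolidin-2-one and LiCl give (R)-3-[(E)-hex-2-enoyl]-4-phenyloxazolidin-2-one F9.
- Commercial 2,4,6-trimethoxyphenylmagnesium bromide with CuBr·SMe2 adds from the face opposite the phenyl group of the chelated imide to give (R)-4-phenyl-3-[(3S)-3-(2,4,6-trimethoxyphenyl)hexanoyl]oxazolidin-2-one F10.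
- LiOH/H2O2 frees (3S)-3-(2,4,6-trimethoxyphenyl)hexanoic acid F11.
- BBr3 in CH2Cl2 removes the three methyl groups, and the triphenol acid lactonises to 15.

Step 6. Acylation may occur at C6, between the two hydroxyl groups, and acid may close the tigloyl phenol to the pyranone before the alkaloid step. The fallback sets out from 13 and comes back at 18. Pechmann condensation of 13 with ethyl 3-oxohexanoate (CH3SO3H) gives 5,7-dihydroxy-4-propyl-2H-chromen-2-one F12, in which C8 is the established site of Friedel–Crafts acylation of 5,7-dihydroxycoumarins. Acylation with 16 and AlCl3 gives 5,7-dihydroxy-8-[(E)-2-methylbut-2-enoyl]-4-propyl-2H-chromen-2-one F13. Quinine-catalysed closure gives (8R,9S)-5-hydroxy-8,9-dimethyl-4-propyl-8,9-dihydro-2H,10H-pyrano[2,3-f]chromene-2,10-dione F14. Hydrogenation of the coumarin double bond (H2, palladium on carbon, EtOAc) gives 18 together with its C4 epimer, (4R,8R,9S)-5-hydroxy-8,9-dimethyl-4-propyl-3,4,8,9-tetrahydro-2H,10H-pyrano[2,3-f]chromene-2,10-dione F15, from which 18 must be separated. This way removes the regiochemical risk at the price of control at C4.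

Step 8. Condensation of the hindered α-branched aldehyde with the acyl-deactivated phenol may be slow. C1 of 12 may epimerise through enol or enamine formation. Intermediate 19 may tautomerise to a styrene or be captured by a second phenol. The fallback sets out from 11 and 18 and comes back at 20.
- LiAlH4 reduces 11 to [(1R,3R)-2,2-dimethyl-3-(prop-1-en-2-yl)cyclobutyl]methanol F16.
- Appel iodination (I2, PPh3, imidazole) gives (1R,3R)-1-(iodomethyl)-2,2-dimethyl-3-(prop-1-en-2-yl)cyclobutane F17.
- Zinc insertion (Zn, LiCl, THF) gives {[(1R,3R)-2,2-dimethyl-3-(prop-1-en-2-yl)cyclobutyl]methyl}zinc iodide F18.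
- N-Iodosuccinimide iodinates 18 at its only free ring position to (4S,8R,9S)-5-hydroxy-6-iodo-8,9-dimethyl-4-propyl-3,4,8,9-tetrahydro-2H,10H-pyrano[2,3-f]chromene-2,10-dione F19.
- Negishi coupling of F18 with the sodium phenoxide of F19 (Pd(OAc)2, SPhos, THF) gives 20.

No carbonyl group then stands next to C1 of the cyclobutane, so that centre cannot epimerise.

Step 9. The catalyst may discriminate the two faces of the planar phenolate only weakly, because both ortho neighbours of the reacting carbon carry oxygen; O-prenylation may fail to revert; attack may occur at the other ortho carbon. The fallback sets out from 20 and comes back at 22. It is an ion-pair alkylation with prenyl bromide, solid Cs2CO3 and a cinchona-derived N-anthracenylmethyl ammonium bromide in toluene at −20 °C, an enantioselective alkylative dearomatisation known for acylphloroglucinols. The bond then forms by SN2 attack inside a chiral ion pair and no longer through a π-allyl complex. This way makes no new compound (entry F0). In either variant the two C8 epimers differ by a large substituent and should be separable by chromatography.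

## Further compounds

F1 | step 3 | (3R)-5-chloro-2,2-dimethyl-3-(prop-1-en-2-yl)cyclopentan-1-one (C5 epimers) | C=C(C)[C@H]1CC(Cl)C(=O)C1(C)C
F2 | step 1 | 4,4,5,5-tetramethyl-2-(prop-1-en-2-yl)-1,3,2-dioxaborolane | C=C(C)B1OC(C)(C)C(C)(C)O1
F3 | step 1 | (3S)-3-(prop-1-en-2-yl)cyclopentan-1-one | C=C(C)[C@H]1CCC(=O)C1
F4 | step 1 | (4S,E)-2-[(dimethylamino)methylidene]-4-(prop-1-en-2-yl)cyclopentan-1-one | C=C(C)[C@H]1C/C(=C\N(C)C)C(=O)C1
F5 | step 1 | (3S,E)-5-[(dimethylamino)methylidene]-2-methyl-3-(prop-1-en-2-yl)cyclopentan-1-one (C2 epimers) | C=C(C)[C@H]1C/C(=C\N(C)C)C(=O)C1C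
F6 | step 1 | (3R,E)-5-[(dimethylamino)methylidene]-2,2-dimethyl-3-(prop-1-en-2-yl)cyclopentan-1-one | C=C(C)[C@H]1C/C(=C\N(C)C)C(=O)C1(C)C
F7 | step 5 | (E)-hex-2-enoic acid | CCC/C=C/C(=O)O
F8 | step 5 | (E)-hex-2-enoic pivalic anhydride | CCC/C=C/C(=O)OC(=O)C(C)(C)C
F9 | step 5 | (R)-3-[(E)-hex-2-enoyl]-4-phenyloxazolidin-2-one | CCC/C=C/C(=O)N1[C@H](c2ccccc2)COC1=O
F10 | step 5 | (R)-4-phenyl-3-[(3S)-3-(2,4,6-trimethoxyphenyl)hexanoyl]oxazolidin-2-one | CCC[C@@H](CC(=O)N1[C@H](c2ccccc2)COC1=O)c1c(OC)cc(OC)cc1OC
F11 | step 5 | (3S)-3-(2,4,6-trimethoxyphenyl)hexanoic acid | CCC[C@@H](CC(=O)O)c1c(OC)cc(OC)cc1OC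
F12 | step 6 | 5,7-dihydroxy-4-propyl-2H-chromen-2-one | CCCc1cc(=O)oc2cc(O)cc(O)c12
F13 | step 6 | 5,7-dihydroxy-8-[(E)-2-methylbut-2-enoyl]-4-propyl-2H-chromen-2-one | C/C=C(\C)C(=O)c1c(O)cc(O)c2c(CCC)cc(=O)oc12
F14 | step 6 | (8R,9S)-5-hydroxy-8,9-dimethyl-4-propyl-8,9-dihydro-2H,10H-pyrano[2,3-f]chromene-2,10-dione | CCCc1cc(=O)oc2c3c(cc(O)c12)O[C@H](C)[C@H](C)C3=O
F15 | step 6 | (4R,8R,9S)-5-hydroxy-8,9-dimethyl-4-propyl-3,4,8,9-tetrahydro-2H,10H-pyrano[2,3-f]chromene-2,10-dione | O=C1C[C@@H](CCC)c2c(O)cc3O[C@H](C)[C@H](C)C(=O)c3c2O1
F16 | step 8 | [(1R,3R)-2,2-dimethyl-3-(prop-1-en-2-yl)cyclobutyl]methanol | C=C(C)[C@H]1C[C@@H](CO)C1(C)C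
F17 | step 8 | (1R,3R)-1-(iodomethyl)-2,2-dimethyl-3-(prop-1-en-2-yl)cyclobutane | C=C(C)[C@H]1C[C@@H](CI)C1(C)C
F18 | step 8 | {[(1R,3R)-2,2-dimethyl-3-(prop-1-en-2-yl)cyclobutyl]methyl}zinc iodide | C=C(C)[C@H]1C[C@@H](C[Zn]I)C1(C)C
F19 | step 8 | (4S,8R,9S)-5-hydroxy-6-iodo-8,9-dimethyl-4-propyl-3,4,8,9-tetrahydro-2H,10H-pyrano[2,3-f]chromene-2,10-dione | O=C1C[C@H](CCC)c2c(O)c(I)c3O[C@H](C)[C@H](C)C(=O)c3c2O1
F0 | step 9 | none | none
A1 | alternative 1 | enol lactone of the target (same structure as 22) | C=C(C)[C@H]1C[C@@H](C[C@@]2(CC=C(C)C)C(=O)C3=C(OC(=O)C[C@@H]3CCC)C4=C2O[C@H](C)[C@H](C)C4=O)C1(C)C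
A2 | alternative 1 | bis(trimethylsilyl) dienol ether of the 4a-propanoyl enol lactone (Z enol ether; C8 and the lactone carbon as in the target) | C=C(C)[C@H]1C[C@@H](C[C@@]2(CC=C(C)C)C(=O)C3=C(OC(=O)C[C@@H]3CCC)C(/C(O[Si](C)(C)C)=C/C)=C2O[Si](C)(C)C)C1(C)C
A3 | alternative 1 | acetaldehyde | CC=O
A4 | alternative 2 | C8-quaternary, C6-alkylated cyclohexane-1,3,5-trione, enol form, tert-butyl ester | C=C(C)[C@H]1C[C@@H](C[C@@]2(CC=C(C)C)C(=O)C([C@@H](CCC)CC(=O)OC(C)(C)C)=C(O)CC2=O)C1(C)C
A5 | alternative 2 | 3,3-dialkyl-6-substituted pyran-2,4-dione (3-prenyl, 3-cyclobutylmethyl, 6-[2-propyl-3-(tert-butoxycarbonyl)propyl]) | C=C(C)[C@H]1C[C@@H](C[C@@]2(CC=C(C)C)C(=O)OC(C[C@@H](CCC)CC(=O)OC(C)(C)C)=CC2=O)C1(C)C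
A6 | alternative 3 | enol lactone fused at C5–C6, C4a unsubstituted | C=C(C)[C@H]1C[C@@H](C[C@@]2(CC=C(C)C)C(=O)C3=C(OC(=O)C[C@@H]3CCC)CC2=O)C1(C)C
A7 | alternative 3 | 2-{[(1S,3R)-2,2-dimethyl-3-(prop-1-en-2-yl)cyclobutyl]methyl}-2-(3-methylbut-2-en-1-yl)cyclohexane-1,3,5-trione | C=C(C)[C@H]1C[C@@H](CC2(CC=C(C)C)C(=O)CC(=O)CC2=O)C1(C)C
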